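## Analysis of the target

The target is a flavone: a benzene ring A (C4a, C5, C6, C7, C8, C8a) fused to a 4-pyranone ring C (O1, C2, C3, C4), with the aryl ring B on C2. Ring A has no hydrogen left (hydroxyls on C5 and C7, methoxyls on C6 and C8, the ring oxygen O1 on C8a and the carbonyl carbon C4 on C4a), ring C carries a methoxyl on C3, and ring B carries hydroxyls on C2' and C4' and a methoxyl on C5'. There is no stereocentre; the only stereochemical element met on the way is the geometry of an enol ether double bond, which ends as the endocyclic C2=C3 bond and therefore need not be controlled rigorously. Four free phenols on two very electron-rich rings make the compound oxidation-prone, above all in base, and four methyl ethers must survive while the phenols are set free, which rules out Lewis-acidic ether cleavage at the end and points to benzyl ethers and hydrogenolysis. The difficulty is regiochemical: a hexasubstituted ring A cannot be completed by electrophilic substitution, and five contiguous oxygen substituents would have to be differentiated one by one if they were put onto a benzene ring. The strategy rests on the pattern of ring A: the oxygens on C5, C7 and C8a are mutually meta, as in a polyketide phloroglucinol, the carbons between them (C6, C8) carry the methoxyls, and C4a carries the acyl carbon C4. Ring A is thus the aromatised form of a 3,5,7-trioxo ester chain with methoxyls on two chain carbons, which can be folded by a Claisen condensation between C4a and C5. The resulting acylphloroglucinol is symmetric about its acyl axis, so the later closure of ring C has no regiochemical choice to make.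

## Retrosynthetic reasoning

**18 to 17.** The last operation is the liberation of the two ring B phenols, so 18 is traced back to its 2',4'-dibenzyl ether 17 by cutting the two O–CH2 bonds. Benzyl ethers are chosen because ring B has to pass strong amide bases, a magnesium alkoxide and a hot oxidising medium, and because their hydrogenolysis leaves the methyl ethers and the chromone untouched. Ring A carries no protecting group at any stage.

**17 to 15.** Ring C is opened at O1–C2, which leads to the 2'-hydroxychalcone 15 with the C3 methoxyl already on the chain. The cut is made here, and not at C4–C4a or O1–C8a, because 15 has two equivalent hydroxyls ortho to the acyl group: whichever one adds to the enone, the same flavone results. The forward reaction has to add a phenol oxygen to the β-carbon (giving flavanone 16 in the flask) and remove two hydrogens without harming the free phenols.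

**15 to 13.** This is the key disconnection: the C4a–C5 bond of ring A. Cutting it unrolls the arene into the open-chain triketo ester 14, whose stable, isolable form is the 4-hydroxy-2-pyrone 13. The bond is cut here because this is the cut that turns a fully substituted arene into a chain in which every oxygen is already placed by the building blocks. What is gained is a ring A with no arene functionalisation and no protecting group. In the forward sense the pyrone cannot cyclise as such: the side-chain carbon and the lactone carbonyl sit 1,3 to each other across the ring oxygen, so a direct attack would have to form a four-membered ring. The lactone must first be opened by the alkoxide to 14, and the Claisen closure then takes place on the open chain.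

**13 to 4 and 12.** The bond between the side-chain methylene (C4a) and the ketone carbonyl (C4) is cut next. This divides the molecule into the ring A precursor 4 and the ester 12, which carries ring B together with C2, C3 and C4. The forward reaction is the carbon acylation of the dianion of 4 at its 6-methyl group and must proceed by 1,2-addition to the unsaturated ester.

**4 to 3, 2 and 1.** Pyrone 4 is opened at its lactone C–O bond to the dioxo ester 3. Removal of the terminal acetyl group from the γ-carbon leads to the keto ester 2, and 2 is the Claisen dimer of 1, assembled from two molecules of it. Two molecules of 1 thus supply C5/C6 and C7/C8 with both ring A methoxyls, and the acetyl unit supplies C8a and C4a.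

**12 to 11 and 1.** The C2=C3 double bond is cut in an aldol-condensation sense. A third molecule of 1 supplies C4, C3 and the C3 methoxyl, so all three methoxyls of the chromone come from the same two-carbon building block.

**11 to 9, 8, 6 and 5.** The formyl group of 11 is removed to give the triether 9, where the only doubly activated, unhindered position is the one required. The methyl ether of 9 is traced to phenol 8, and 8 to aldehyde 6 by an aryl-migration oxidation that turns the formyl carbon into the future C5' oxygen. Compound 6 is the dibenzyl ether of commercial 5, which provides the 1,3-dioxygen pattern of ring B.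

## Alternatives that were turned down

Alternative 1: ring A from a commercial arene, copper closure of O1–C8a.
- Disconnection: ring C is cut at O1–C8a. Ring A comes from 1-(4-hydroxy-3,5-dimethoxyphenyl)ethan-1-one A3 (acetosyringone), whose three oxygens already match C6, C7 and C8.
- Forward key step: after benzylation and bromination ortho to the acetyl group, the bromoaryl diketone A2 is assembled. Its enol oxygen displaces the ortho bromide under copper catalysis with a phenanthroline-type ligand and a carbonate base (intramolecular Ullmann-type O-arylation), giving chromone A1.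
- For: the ring closure is dependable and insensitive to the flanking methoxyl, the starting arene is cheap, and the C6/C7/C8 oxygens are differentiated from the start. On robustness of the ring-forming step this route is stronger than the chosen one.
- Against: A3 has hydrogen at both positions ortho to the acetyl group. One becomes C8a, the other stays as C5–H in A1, so the chelated C5 hydroxyl would have to be installed by a late carbonyl-directed C–H oxidation. That step would run on a substrate with three benzyl ethers and an electron-rich ring B with two free positions, and it is the least predictable step at the very end. The central methoxyl of A2 is also absent from A3 and needs an extra α-oxygenation.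
- Comparison: the chosen route delivers all five ring A oxygens and the C3 methoxyl together from one building block. Its uncertainty lies mid-route on cheap material rather than in a final C–H oxidation.

Alternative 2: squarate ring expansion onto a pyranone, forming C8–C8a.
- Disconnection: ring A is removed from a pyranone that already carries ring B, by cutting C8–C8a and, one step earlier, C4a–C5.
- Forward key step: an organometallic derived from the ring B pyranone half adds to one carbonyl of the mixed squarate A6 to give the hydroxycyclobutenone A5. Heating opens the four-membered ring to a vinylketene (4π), which closes onto the pyranone double bond (6π) and tautomerises to hydroquinone A4 (Moore-type rearrangement).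
- For: it is convergent and reagent-free, it builds ring A with all its oxygens, and it has ring C in place beforehand, so no oxidative cyclisation is needed. Its C7 oxygen is individually addressable, which is more differentiation than the chosen route can offer.
- Against: the substitution pattern of A4 depends on which carbonyl of A6 is attacked, and the two differ only in a remote alkoxy group. A carbanion on a 4-pyranone is hard to generate beside its own electrophilic vinylogous ester. A4 is an oxidation-prone 5,8-hydroquinone that still needs selective methylation at C8–OH, acid removal of the tert-butyl group and hydrogenolysis: three steps and two kinds of deprotection after the key step.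
- Comparison: the target needs no distinction between the C5 and C7 oxygens, so this extra control buys nothing here. The chosen route uses the symmetry of the phloroglucinol to remove the regiochemical question and finishes in two steps.

Alternative 3: Friedel–Crafts closure of C4–C4a at the lone ring A carbon.
- Disconnection: ring C is cut at C4–C4a, leading to the aryloxy acrylic acid A8, itself made from the pentaoxygenated phenol A9.
- Forward key step: A8 is activated as a mixed anhydride with a perfluoroacyl anhydride, and the acylium carbon attacks the only free carbon of ring A to give chromone A7.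
- For: the regiochemistry cannot fail, since there is one C–H and it is activated by ortho and para oxygens. This type of closure is classical for chromones. A7 is one hydrogenolysis from the target, so the end game is shorter than in the chosen route and contains no oxidation beside free phenols. On these points Alternative 3 is the stronger plan.
- Against: the whole difficulty is moved into A9, a benzene with five contiguous oxygens of three kinds that must be installed and differentiated stepwise. A8 needs a defined geometry (carboxyl cis to the aryloxy group) and its assembly from the hindered phenol A9 is not trivial. The strong acid released on activation threatens benzyl ethers on such electron-rich rings.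
- Comparison: the chosen route reaches the same oxygen pattern without ever functionalising an arene. It trades a secure ring closure for a much shorter supply of ring A.

Key step: step 10

Assumption: compounds 2, 3, 14 and 16 contain configurationally labile stereocentres and are handled as racemic mixtures of tautomers and diastereomers, so their SMILES carry no stereodescriptors; the target is achiral.

## Route

Step 1
Reactants: 1 methyl methoxyacetate (2 equiv)
Product: 2 methyl 2,4-dimethoxy-3-oxobutanoate
Conditions: NaH (0.55 equiv), cat. MeOH, toluene, 0 °C to 60 °C; then cold aq. HCl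
Reagents that add atoms: methyl methoxyacetate (second equivalent of 1, the acyl acceptor), COCC(=O)OC
Why: Claisen self-condensation in which the enolate of one molecule of 1 acylates the ester carbonyl of a second molecule with loss of methanol; the equilibrium is drawn to the product because the β-keto ester keeps one acidic C2–H and is stored as its sodium enolate.

Step 2
Reactants: 2 methyl 2,4-dimethoxy-3-oxobutanoate
Product: 3 methyl 2,4-dimethoxy-3,5-dioxohexanoate
Conditions: LiN(iPr)2 (2.2 equiv), THF, −78 to −20 °C; N-methoxy-N-methylacetamide, −78 to 0 °C; aq. HCl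
Reagents that add atoms: N-methoxy-N-methylacetamide, CC(=O)N(C)OC
Why: γ-Acylation of a β-keto ester dianion: the second deprotonation can only occur at C4, and this more basic carbanion attacks the Weinreb amide, whose chelated tetrahedral adduct masks the new ketone until work-up, so the product cannot quench unreacted dianion.

Step 3
Reactants: 3 methyl 2,4-dimethoxy-3,5-dioxohexanoate
Product: 4 4-hydroxy-3,5-dimethoxy-6-methyl-2H-pyran-2-one
Conditions: DBU, toluene, reflux; aq. HCl wash
Reagents that add atoms: none
Why: Base-mediated lactonisation of a 3,5-dioxo ester: the enol oxygen of the C5 ketone attacks the ester (6-exo-trig), methanol is lost and the product is held as a vinylogous acid; this is the standard closure of 2,4-disubstituted 3,5-dioxo esters to 4-hydroxy-2-pyrones.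

Step 4
Reactants: 5 2,4-dihydroxybenzaldehyde
Product: 6 2,4-bis(benzyloxy)benzaldehyde
Conditions: BnBr (2.3 equiv), K2CO3, DMF, 60 °C
Reagents that add atoms: benzyl bromide, BrCc1ccccc1
Why: Williamson etherification; warming in DMF also alkylates the hydrogen-bonded 2-hydroxyl.

Step 5
Reactants: 6 2,4-bis(benzyloxy)benzaldehyde
Product: 8 2,4-bis(benzyloxy)phenol, via 2,4-bis(benzyloxy)phenyl formate 7 (not isolated)
Conditions: mCPBA, CH2Cl2, 0 °C to rt; then K2CO3 (cat.), MeOH, rt
Reagents that add atoms: 3-chloroperoxybenzoic acid (mCPBA), OOC(=O)c1cccc(Cl)c1
Why: Baeyer–Villiger (Dakin-type) oxidation: the aryl group, made electron-rich by ortho and para alkoxy groups, migrates in preference to hydride to give the aryl formate, which is cleaved by methanolysis.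

Step 6
Reactants: 8 2,4-bis(benzyloxy)phenol
Product: 9 2,4-bis(benzyloxy)-1-methoxybenzene
Conditions: MeI, K2CO3, acetone, reflux
Reagents that add atoms: iodomethane, CI
Why: Williamson O-methylation of the only free phenol.

Step 7
Reactants: 9 2,4-bis(benzyloxy)-1-methoxybenzene
Product: 11 2,4-bis(benzyloxy)-5-methoxybenzaldehyde, via aryl iminium chloride 10 (not isolated)
Conditions: POCl3, DMF, 0 to 70 °C; then ice–water
Reagents that add atoms: N,N-dimethylformamide, CN(C)C=O; water, O
Why: Vilsmeier–Haack formylation: C5 is para to one benzyloxy group and ortho to the other, whereas C3 is shielded between two benzyloxy groups and C6 is activated by the methoxyl alone, the same orientation as in the formylation of 1,2,4-trialkoxybenzenes.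

Step 8
Reactants: 11 2,4-bis(benzyloxy)-5-methoxybenzaldehyde; 1 methyl methoxyacetate
Product: 12 methyl (2Z)-3-[2,4-bis(benzyloxy)-5-methoxyphenyl]-2-methoxyprop-2-enoate
Conditions: 1 (3 equiv), NaOMe (1.5 equiv), MeOH–toluene, 0 to 50 °C; AcOH
Reagents that add atoms: none
Why: Aldol condensation of an alkoxyacetate enolate with a non-enolisable aryl aldehyde followed by E1cB loss of water (Claisen–Schmidt type); under these equilibrating conditions the aryl group should end trans to the ester, which is the Z isomer.

Step 9
Reactants: 4 4-hydroxy-3,5-dimethoxy-6-methyl-2H-pyran-2-one; 12 methyl (2Z)-3-[2,4-bis(benzyloxy)-5-methoxyphenyl]-2-methoxyprop-2-enoate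
Product: 13 6-{(3Z)-4-[2,4-bis(benzyloxy)-5-methoxyphenyl]-3-methoxy-2-oxobut-3-en-1-yl}-4-hydroxy-3,5-dimethoxy-2H-pyran-2-one
Conditions: 4 (2.1 equiv), LiN(iPr)2 (4.3 equiv), THF, −78 to −20 °C; then 12 (1 equiv), −78 to 0 °C; aq. HCl
Reagents that add atoms: none
Why: Ester acylation of the O,C-dianion of a 4-hydroxy-6-methyl-2-pyrone, a known reaction that includes cinnamate esters: C3 and C5 are blocked by methoxyls, so the 6-methyl is the only carbon acid, the second equivalent of dianion serves as base for the more acidic product, and the α-methoxy, β-(dialkoxyaryl) acrylate is too poor a Michael acceptor to divert the hard carbanion from 1,2-addition.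

Step 10
Reactants: 13 6-{(3Z)-4-[2,4-bis(benzyloxy)-5-methoxyphenyl]-3-methoxy-2-oxobut-3-en-1-yl}-4-hydroxy-3,5-dimethoxy-2H-pyran-2-one
Product: 15 (2Z)-3-[2,4-bis(benzyloxy)-5-methoxyphenyl]-2-methoxy-1-(2,4,6-trihydroxy-3,5-dimethoxyphenyl)prop-2-en-1-one, via open-chain triketo ester 14 (not isolated)
Conditions: Mg(OMe)2 (8 equiv), anhydrous MeOH, reflux, argon; then cold 1 M HCl
Reagents that add atoms: none
Why: Mg(OMe)2 deprotonates the 4-hydroxyl and the side-chain methylene, and methoxide opens the lactone to the magnesium-chelated triketo ester 14; a direct attack of the methylene carbon on the carbonyl of the intact pyrone is impossible because it would close a four-membered ring across the ring oxygen. In 14 the doubly activated methylene carbon (C4a), held as a magnesium β-diketonate, attacks the ester carbonyl (C5) in an allowed 6-(enolendo)-exo-trig Claisen (Dieckmann-type) closure, methoxide leaves, and the cyclohexane-1,3,5-trione tautomerises irreversibly to the acylphloroglucinol, which is ring A. The closest known reaction is the Mg(OMe)2-induced conversion of 6-(2-oxoalkyl)-4-hydroxy-2-pyrones and 3,5,7-trioxo esters into acylphloroglucinols, the laboratory counterpart of the chalcone-forming fold in biosynthesis. No stereocentre is formed; the Z enol ether lies outside the reacting enolate and should survive, and either geometry would converge in step 11. The step needs the Claisen mode to win over the aldol mode (ester α-carbon onto the C4 ketone), over re-lactonisation and over retro-Claisen cleavage. The aldol adduct would carry a quaternary methoxy-bearing carbon and cannot dehydrate to an arene, so it can only revert; re-lactonisation merely returns the pyrone anion; and magnesium chelation keeps the polyketone as enolates that methoxide does not cleave, while anhydrous methanol excludes retro-aldol loss of the aldehyde. Because ring A of 15 is symmetric about the acyl axis, it is immaterial which chain terminus is called C5 and which C8a.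

Step 11
Reactants: 15 (2Z)-3-[2,4-bis(benzyloxy)-5-methoxyphenyl]-2-methoxy-1-(2,4,6-trihydroxy-3,5-dimethoxyphenyl)prop-2-en-1-one
Product: 17 2-[2,4-bis(benzyloxy)-5-methoxyphenyl]-5,7-dihydroxy-3,6,8-trimethoxy-4H-chromen-4-one, via 3-methoxyflavanone 16 (not isolated)
Conditions: I2 (0.1 equiv), DMSO, 120 °C
Reagents that add atoms: none
Why: Iodine/DMSO oxidative cyclisation of a 2'-hydroxychalcone: an ortho phenol adds to the enone β-carbon (6-endo-trig oxa-Michael) to give flavanone 16, α-iodination at C3 and loss of HI give the chromone, and DMSO reoxidises HI so that iodine stays catalytic; both ortho hydroxyls give the same product and ring A has no free carbon to iodinate.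

Step 12
Reactants: 17 2-[2,4-bis(benzyloxy)-5-methoxyphenyl]-5,7-dihydroxy-3,6,8-trimethoxy-4H-chromen-4-one
Product: 18 2-(2,4-dihydroxy-5-methoxyphenyl)-5,7-dihydroxy-3,6,8-trimethoxy-4H-chromen-4-one (5,7,2',4'-tetrahydroxy-3,6,8,5'-tetramethoxyflavone)
Conditions: H2 (1 atm), 10% Pd/C, EtOAc–MeOH, rt
Reagents that add atoms: none
Why: Hydrogenolysis of two aryl benzyl ethers; the tetrasubstituted, cross-conjugated C2=C3 bond of the flavone and the methyl ethers should be inert under these mild conditions.

## Compound list

1 | methyl methoxyacetate | COCC(=O)OC | starting material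
2 | methyl 2,4-dimethoxy-3-oxobutanoate (racemic) | COCC(=O)C(OC)C(=O)OC | intermediate
3 | methyl 2,4-dimethoxy-3,5-dioxohexanoate (mixture of tautomers and diastereomers) | CC(=O)C(OC)C(=O)C(OC)C(=O)OC | intermediate
4 | 4-hydroxy-3,5-dimethoxy-6-methyl-2H-pyran-2-one | Cc1oc(=O)c(OC)c(O)c1OC | intermediate
5 | 2,4-dihydroxybenzaldehyde | O=Cc1ccc(O)cc1O | starting material
6 | 2,4-bis(benzyloxy)benzaldehyde | O=Cc1ccc(OCc2ccccc2)cc1OCc1ccccc1 | intermediate
7 | 2,4-bis(benzyloxy)phenyl formate | O=COc1ccc(OCc2ccccc2)cc1OCc1ccccc1 | intermediate (not isolated)
8 | 2,4-bis(benzyloxy)phenol | Oc1ccc(OCc2ccccc2)cc1OCc1ccccc1 | intermediate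
9 | 2,4-bis(benzyloxy)-1-methoxybenzene | COc1ccc(OCc2ccccc2)cc1OCc1ccccc1 | intermediate
10 | N-{[2,4-bis(benzyloxy)-5-methoxyphenyl]methylidene}-N-methylmethanaminium chloride | C[N+](C)=Cc1cc(OC)c(OCc2ccccc2)cc1OCc1ccccc1.[Cl-] | intermediate (not isolated)
11 | 2,4-bis(benzyloxy)-5-methoxybenzaldehyde | COc1cc(C=O)c(OCc2ccccc2)cc1OCc1ccccc1 | intermediate
12 | methyl (2Z)-3-[2,4-bis(benzyloxy)-5-methoxyphenyl]-2-methoxyprop-2-enoate | COC(=O)/C(OC)=C/c1cc(OC)c(OCc2ccccc2)cc1OCc1ccccc1 | intermediate
13 | 6-{(3Z)-4-[2,4-bis(benzyloxy)-5-methoxyphenyl]-3-methoxy-2-oxobut-3-en-1-yl}-4-hydroxy-3,5-dimethoxy-2H-pyran-2-one | O=c1oc(CC(=O)/C(OC)=C/c2cc(OC)c(OCc3ccccc3)cc2OCc2ccccc2)c(OC)c(O)c1OC | intermediate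
14 | methyl (8Z)-9-[2,4-bis(benzyloxy)-5-methoxyphenyl]-2,4,8-trimethoxy-3,5,7-trioxonon-8-enoate (magnesium chelate, mixture of tautomers) | COC(=O)C(OC)C(=O)C(OC)C(=O)CC(=O)/C(OC)=C/c1cc(OC)c(OCc2ccccc2)cc1OCc1ccccc1 | intermediate (not isolated)
15 | (2Z)-3-[2,4-bis(benzyloxy)-5-methoxyphenyl]-2-methoxy-1-(2,4,6-trihydroxy-3,5-dimethoxyphenyl)prop-2-en-1-one | COc1c(O)c(OC)c(O)c(C(=O)/C(OC)=C/c2cc(OC)c(OCc3ccccc3)cc2OCc2ccccc2)c1O | intermediate
16 | 2-[2,4-bis(benzyloxy)-5-methoxyphenyl]-5,7-dihydroxy-3,6,8-trimethoxy-2,3-dihydro-4H-chromen-4-one (racemic, both diastereomers) | COC1C(=O)c2c(O)c(OC)c(O)c(OC)c2OC1c1cc(OC)c(OCc2ccccc2)cc1OCc1ccccc1 | intermediate (not isolated)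
17 | 2-[2,4-bis(benzyloxy)-5-methoxyphenyl]-5,7-dihydroxy-3,6,8-trimethoxy-4H-chromen-4-one | COc1cc(-c2oc3c(OC)c(O)c(OC)c(O)c3c(=O)c2OC)c(OCc2ccccc2)cc1OCc1ccccc1 | intermediate
18 | 2-(2,4-dihydroxy-5-methoxyphenyl)-5,7-dihydroxy-3,6,8-trimethoxy-4H-chromen-4-one | COc1cc(-c2oc3c(OC)c(O)c(OC)c(O)c3c(=O)c2OC)c(O)cc1O | target

## Step count and risks

Total step count: 12. Longest linear sequence: 9 steps (steps 4 to 12, from 5 to 18); the pyrone branch (steps 1 to 3) joins at step 9.

**Step 10 (key step).** The chelated pyrone anion, made more electron-rich by two methoxyls, may resist methanolysis. Once the chain is open, retro-Claisen fragmentation of the α-alkoxy polyketone by methoxide may outrun the fold, and reversible methoxide addition to the enone may tie up material.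

Fallback: setting out from 11 and coming back to the route at 15, ring A is made from an arene instead of a chain. Benzene-1,3,5-triol F1 is converted with chloromethyl methyl ether and iPr2NEt into 1,3,5-tris(methoxymethoxy)benzene F2. Two equivalents of N-bromosuccinimide in DMF give 2,4-dibromo-1,3,5-tris(methoxymethoxy)benzene F3, and copper-catalysed methoxylation (NaOMe, CuI, DMF–MeOH, 110 °C) gives 2,4-dimethoxy-1,3,5-tris(methoxymethoxy)benzene F4. Lithiation of the one remaining ring position, which lies between two directing acetal groups (n-BuLi, THF, 0 °C), and acylation with N,2-dimethoxy-N-methylacetamide give 1-[3,5-dimethoxy-2,4,6-tris(methoxymethoxy)phenyl]-2-methoxyethan-1-one F5. Claisen–Schmidt condensation of F5 with 11 (KOH, EtOH) gives (2Z)-3-[2,4-bis(benzyloxy)-5-methoxyphenyl]-1-[3,5-dimethoxy-2,4,6-tris(methoxymethoxy)phenyl]-2-methoxyprop-2-en-1-one F6. HCl in MeOH at 40 °C removes the three acetals and returns 15; any flavanone 16 formed here is equally a substrate for step 11.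

**Step 9.** Carbon acylation may be slow or incomplete because the enol-ether ester is a weak electrophile, because the dilithium salt of 4 is poorly soluble, or because proton transfer from the product quenches the dianion. Conjugate addition is a minor concern.

Fallback: setting out from 12 and coming back to the route at 13, the ester is replaced by the more electrophilic aldehyde. Reduction of 12 with iBu2AlH (CH2Cl2, −78 °C) gives (2Z)-3-[2,4-bis(benzyloxy)-5-methoxyphenyl]-2-methoxyprop-2-en-1-ol F7, and MnO2 oxidises it to (2Z)-3-[2,4-bis(benzyloxy)-5-methoxyphenyl]-2-methoxyprop-2-enal F8. Aldol addition of the dianion of 4 to F8 gives 6-{(3Z)-4-[2,4-bis(benzyloxy)-5-methoxyphenyl]-2-hydroxy-3-methoxybut-3-en-1-yl}-4-hydroxy-3,5-dimethoxy-2H-pyran-2-one F9 (racemic). Oxidation of the allylic alcohol of F9 with Dess–Martin periodinane returns 13.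

**Step 11.** Over-oxidation of the trihydroxyaryl ring, iodination of ring B between its two benzyloxy groups, or acid-induced loss of benzyl ethers at 120 °C may compete with the dehydrogenation.

Fallback: setting out from 15 and coming back to the route at 18, cyclisation and dehydrogenation are separated and the reactive 7-hydroxyl is masked. Compound 15 is isomerised with NaOAc in refluxing EtOH to flavanone 16, which is isolated. The unchelated 7-hydroxyl is benzylated selectively (BnBr, 1 equiv, K2CO3, acetone) to give 7-(benzyloxy)-2-[2,4-bis(benzyloxy)-5-methoxyphenyl]-5-hydroxy-3,6,8-trimethoxy-2,3-dihydro-4H-chromen-4-one F10. DDQ in refluxing dioxane dehydrogenates F10 to 7-(benzyloxy)-2-[2,4-bis(benzyloxy)-5-methoxyphenyl]-5-hydroxy-3,6,8-trimethoxy-4H-chromen-4-one F11. Hydrogenolysis of all three benzyl ethers (H2, Pd/C) gives 18.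

**Step 2.** Proton transfer from the enolisable acetyl donor to the strongly basic γ-carbanion, or O-acylation, may take the place of carbon acylation.

Fallback: setting out from 2 and coming back to the route at 3, the dianion of 2 is added to acetaldehyde, which reacts faster than it is enolised, to give methyl 5-hydroxy-2,4-dimethoxy-3-oxohexanoate F12 (mixture of diastereomers). Oxidation of F12 with Dess–Martin periodinane gives 3.

## Further compounds

F1 | step 10 | benzene-1,3,5-triol (phloroglucinol) | Oc1cc(O)cc(O)c1
F2 | step 10 | 1,3,5-tris(methoxymethoxy)benzene | COCOc1cc(OCOC)cc(OCOC)c1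
F3 | step 10 | 2,4-dibromo-1,3,5-tris(methoxymethoxy)benzene | COCOc1cc(OCOC)c(Br)c(OCOC)c1Br
F4 | step 10 | 2,4-dimethoxy-1,3,5-tris(methoxymethoxy)benzene | COCOc1cc(OCOC)c(OC)c(OCOC)c1OC
F5 | step 10 | 1-[3,5-dimethoxy-2,4,6-tris(methoxymethoxy)phenyl]-2-methoxyethan-1-one | COCC(=O)c1c(OCOC)c(OC)c(OCOC)c(OC)c1OCOC
F6 | step 10 | (2Z)-3-[2,4-bis(benzyloxy)-5-methoxyphenyl]-1-[3,5-dimethoxy-2,4,6-tris(methoxymethoxy)phenyl]-2-methoxyprop-2-en-1-one | COCOc1c(OC)c(OCOC)c(OC)c(OCOC)c1C(=O)/C(OC)=C/c1cc(OC)c(OCc2ccccc2)cc1OCc1ccccc1
F7 | step 9 | (2Z)-3-[2,4-bis(benzyloxy)-5-methoxyphenyl]-2-methoxyprop-2-en-1-ol | OC/C(OC)=C/c1cc(OC)c(OCc2ccccc2)cc1OCc1ccccc1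
F8 | step 9 | (2Z)-3-[2,4-bis(benzyloxy)-5-methoxyphenyl]-2-methoxyprop-2-enal | O=C/C(OC)=C/c1cc(OC)c(OCc2ccccc2)cc1OCc1ccccc1
F9 | step 9 | 6-{(3Z)-4-[2,4-bis(benzyloxy)-5-methoxyphenyl]-2-hydroxy-3-methoxybut-3-en-1-yl}-4-hydroxy-3,5-dimethoxy-2H-pyran-2-one (racemic) | O=c1oc(CC(O)/C(OC)=C/c2cc(OC)c(OCc3ccccc3)cc2OCc2ccccc2)c(OC)c(O)c1OC
F10 | step 11 | 7-(benzyloxy)-2-[2,4-bis(benzyloxy)-5-methoxyphenyl]-5-hydroxy-3,6,8-trimethoxy-2,3-dihydro-4H-chromen-4-one (racemic, both diastereomers) | COC1C(=O)c2c(O)c(OC)c(OCc3ccccc3)c(OC)c2OC1c1cc(OC)c(OCc2ccccc2)cc1OCc1ccccc1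
F11 | step 11 | 7-(benzyloxy)-2-[2,4-bis(benzyloxy)-5-methoxyphenyl]-5-hydroxy-3,6,8-trimethoxy-4H-chromen-4-one | COc1cc(-c2oc3c(OC)c(OCc4ccccc4)c(OC)c(O)c3c(=O)c2OC)c(OCc2ccccc2)cc1OCc1ccccc1
F12 | step 2 | methyl 5-hydroxy-2,4-dimethoxy-3-oxohexanoate (mixture of diastereomers) | CC(O)C(OC)C(=O)C(OC)C(=O)OC
A1 | alternative 1 | 7-(benzyloxy)-2-[2,4-bis(benzyloxy)-5-methoxyphenyl]-3,6,8-trimethoxy-4H-chromen-4-one | COc1cc(-c2oc3c(OC)c(OCc4ccccc4)c(OC)cc3c(=O)c2OC)c(OCc2ccccc2)cc1OCc1ccccc1
A2 | alternative 1 | 1-[4-(benzyloxy)-2-bromo-3,5-dimethoxyphenyl]-3-[2,4-bis(benzyloxy)-5-methoxyphenyl]-2-methoxypropane-1,3-dione (racemic) | COc1cc(C(=O)C(OC)C(=O)c2cc(OC)c(OCc3ccccc3)c(OC)c2Br)c(OCc2ccccc2)cc1OCc1ccccc1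
A3 | alternative 1 | 1-(4-hydroxy-3,5-dimethoxyphenyl)ethan-1-one (acetosyringone) | CC(=O)c1cc(OC)c(O)c(OC)c1
A4 | alternative 2 | 2-[2,4-bis(benzyloxy)-5-methoxyphenyl]-7-tert-butoxy-5,8-dihydroxy-3,6-dimethoxy-4H-chromen-4-one | COc1c(-c2cc(OC)c(OCc3ccccc3)cc2OCc2ccccc2)oc2c(O)c(OC(C)(C)C)c(OC)c(O)c2c1=O
A5 | alternative 2 | 4-{6-[2,4-bis(benzyloxy)-5-methoxyphenyl]-5-methoxy-4-oxo-4H-pyran-3-yl}-2-tert-butoxy-4-hydroxy-3-methoxycyclobut-2-en-1-one (racemic) | COC1=C(OC(C)(C)C)C(=O)C1(O)c1coc(-c2cc(OC)c(OCc3ccccc3)cc2OCc2ccccc2)c(OC)c1=O
A6 | alternative 2 | 3-tert-butoxy-4-methoxycyclobut-3-ene-1,2-dione | COC1=C(OC(C)(C)C)C(=O)C1=O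
A7 | alternative 3 | 5,7-bis(benzyloxy)-2-[2,4-bis(benzyloxy)-5-methoxyphenyl]-3,6,8-trimethoxy-4H-chromen-4-one | COc1cc(-c2oc3c(OC)c(OCc4ccccc4)c(OC)c(OCc4ccccc4)c3c(=O)c2OC)c(OCc2ccccc2)cc1OCc1ccccc1
A8 | alternative 3 | (2E)-3-[3,5-bis(benzyloxy)-2,4-dimethoxyphenoxy]-3-[2,4-bis(benzyloxy)-5-methoxyphenyl]-2-methoxyprop-2-enoic acid | OC(=O)/C(OC)=C(/c1cc(OC)c(OCc2ccccc2)cc1OCc1ccccc1)Oc1cc(OCc2ccccc2)c(OC)c(OCc2ccccc2)c1OC
A9 | alternative 3 | 3,5-bis(benzyloxy)-2,4-dimethoxyphenol | Oc1cc(OCc2ccccc2)c(OC)c(OCc2ccccc2)c1OC
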